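The trap is to take D that is not yet in an adduct for D still waiting for E.

| flask | D | E | remark | time |
|---|---|---|---|---|
| Sunday's | 12 mM | 0.28 equiv | run made earlier |  |
| Tuesday's | 12 mM | 1.6 equiv | run made earlier |  |
| west | 12 mM | 0.500 equiv |  | 5.0 min |
| south-east | 12 mM | 2.00 equiv |  | 5.0 min |

| run | time / min | J / % | Q / % |
|---|---|---|---|
| Sunday's | 0.200 | 0 | 2.4 |
| Sunday's | 0.417 | 0 | 5.2 |
| Sunday's | 0.667 | 0.9 | 6.2 |
| Sunday's | 1.33 | 1.5 | 8.9 |
| Sunday's | 2.50 | 2.3 | 11.4 |
| Tuesday's | 0.200 | 2.5 | 14.3 |
| Tuesday's | 0.667 | 13.1 | 26.6 |
| Tuesday's | 1.33 | 24.3 | 30.4 |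
| Tuesday's | 2.00 | 30.2 | 31.0 |
| Tuesday's | 2.50 | 35.3 | 29.0 |

(each reading ± 0.5 percentage points)

- in percentages every species weighs as the D in it: one G counts as two
- for Z the L are counted in
- reactions considered so far: 2 D -> G; E + X -> J + Z; D + Z <-> L; D + E -> Q + Z; D + E -> X + Z; E + Q -> J + Z

- which of these holds the largest part of the D at the end of west (D / Q / J / X)
- which of these holds the largest part of the D at the end of south-east (D / Q / J / X)
- final J in west, as a percentage of the D charged

Count turnovers in Tuesday's run at 2.50 min. One Q (mono adduct) spent one E and one J (bis adduct) two, so the spent E, X apart, comes to 99.6% of the D charged, out of 1.6 equiv put in. Q and J together hold 64.3% of D. Both partners seem to remain, yet the first 0.200 min added 16.8% and the last stretch from 2.00 min added less, 3.1 percentage points. With E still there, I take the partner that fell to be D, leaving unseen, most plausibly as G (other product).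

So I carry a loss number λ, a rough selectivity factor: D outside Q and J per D inside them, times the equivalents of E, 0.888. It counts leftover D and X as lost. Addition runs with E, so I divide by E: west, at 0.500 equiv, should have 1.78 D outside Q and J per D in them, which puts 36.0% of the D in Q and J together.

The forecast says D for west, J for south-east and J 10.5%, “so unreacted D stays largest”. My 36.0% is a share for Q and J, and λ does not split the rest among D, X and G; taking J at the forecast's 10.5% leaves Q at 25.5%, and I judge D to stand below that, so I differ and say Q.

West ends with Q on top, 18.4% against D 9.62%, with J 10.3% and G 55.8%; south-east ends with J at 57.6%.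

    2 D → G (k = 0.820 /M/s)
    E + X → J + Z (k = 2.60 /M/s)
    D + Z ⇌ L, settled at all times (K = 27.0 /M)
    D + E → Q + Z (k = 0.990 /M/s)
    D + E → X + Z (k = 0.560 /M/s)
    E + Q → J + Z (k = 0.350 /M/s)

West's D outside Q and J per D in them is 2.48, against 1.78 from λ; a neighbour flask, west with 1.20 equiv of E, gives 0.669 against 0.740. At 5.00 min in west, D is still used by the step to G 2.5 times as fast as by the step to Q.

(The readings are calculated with made-up constants, noise included.)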